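## Retrosynthetic overview

1. Target ⇐ late acylations (methacrylate on the C-14 OH, acetates on the C-1 and C-6 OH) and Eschenmoser α-methylenation of a trans-fused lactone diol; the C-6 carbinol ⇐ L-Selectride reduction of a cyclohexenone.
2. C-14 ⇐ Stille hydroxymethylation of a vinyl triflate; cyclohexene ring ⇐ intramolecular Claisen condensation (C-5–C-10 bond) of a δ-keto ester.
3. Key C-6–C-7 bond ⇐ decatungstate-photocatalysed acyl-radical addition of a citronellal-derived aldehyde to a γ-substituted butenolide, which sets C-7 anti to C-8.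
4. Stereocentres: C-4 is bought in (S)-citronellal and C-8 in dimethyl (R)-malate; C-7 is relayed from C-8 and C-6 from C-7.
5. Ring order: butenolide (the lactone) first, then the cyclohexenone by Claisen closure, exocyclic methylene last.

Assumption: the configuration is taken exactly from the SMILES (trans-fused γ-lactone, C-6 acetate cis to the C-7–C-11 bond); locants follow eudesmane numbering (C-4 side-chain stereocentre, C-5=C-10 ring alkene, C-6 OAc carbon, C-7/C-8 ring fusion, C-11=C-13 methylene, C-14 CH2O).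

## Route

Step 1
Reactants: 1 (S)-citronellal
Product: 2 (6S)-8,8-dimethoxy-2,6-dimethyloct-2-ene
Conditions: HC(OMe)3, cat. TsOH·H2O, MeOH, 0 °C → rt
Reagents that add atoms: trimethyl orthoformate, COC(OC)OC
Why: Acid-catalysed acetalisation with orthoformate as water scavenger masks the aldehyde under conditions too mild for the Prins/ene cyclisation of citronellal; the β-stereocentre is not touched.

Step 2
Reactants: 2 (6S)-8,8-dimethoxy-2,6-dimethyloct-2-ene
Product: 3 (4S)-6,6-dimethoxy-4-methylhexan-1-ol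
Conditions: O3, CH2Cl2/MeOH, −78 °C; then NaBH4, −78 → 0 °C
Reagents that add atoms: ozone, [O-][O+]=O
Why: Ozonolysis of the only alkene with reductive (borohydride) work-up gives the primary alcohol directly, the acetal being inert.

Step 3
Reactants: 3 (4S)-6,6-dimethoxy-4-methylhexan-1-ol
Product: 5 (3S)-6-[(tert-butyldiphenylsilyl)oxy]-3-methylhexanal, via silyl ether acetal 4 (not isolated)
Conditions: TBDPSCl, imidazole, CH2Cl2, rt; then 1 M HCl, THF, rt
Reagents that add atoms: tert-butyl(chloro)diphenylsilane, CC(C)(C)[Si](Cl)(c1ccccc1)c1ccccc1; water, O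
Why: Silylation of the primary alcohol followed by acetal hydrolysis, which the acid-stable TBDPS ether survives, frees the aldehyde needed for acyl-radical generation.

Step 4
Reactants: 6 dimethyl (R)-malate
Product: 7 methyl (3R)-3,4-dihydroxybutanoate
Conditions: BH3·SMe2 (1.05 equiv), NaBH4 (5 mol%), THF, 0 °C → rt; MeOH quench
Reagents that add atoms: none
Why: Hydroxyl-directed borane reduction (Saito–Moriwake conditions) reduces only the ester next to the hydroxyl through a cyclic alkoxyborane, leaving the stereocentre and the distal ester intact.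

Step 5
Reactants: 7 methyl (3R)-3,4-dihydroxybutanoate
Product: 9 methyl 2-[(2R)-5-oxo-2,5-dihydrofuran-2-yl]acetate, via hydroxy aldehyde 8 (not isolated)
Conditions: TEMPO (10 mol%), PhI(OAc)2, CH2Cl2, 0 °C; then Ph3P=C=C=O, toluene, 60 °C
Reagents that add atoms: (triphenylphosphoranylidene)ketene (Bestmann ylide), O=C=C=P(c1ccccc1)(c1ccccc1)c1ccccc1
Why: Primary-selective oxoammonium oxidation gives the α-hydroxy aldehyde, whose hydroxyl adds to the ketene ylide and then closes by intramolecular Wittig olefination to the butenolide, so the ring alkene is necessarily Z and the carbinol stereocentre is retained.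

Step 6
Reactants: 5 (3S)-6-[(tert-butyldiphenylsilyl)oxy]-3-methylhexanal; 9 methyl 2-[(2R)-5-oxo-2,5-dihydrofuran-2-yl]acetate
Product: 10 methyl 2-[(2R,3S)-3-{(3S)-6-[(tert-butyldiphenylsilyl)oxy]-3-methylhexanoyl}-5-oxooxolan-2-yl]acetate
Conditions: 5 (1.3 equiv), (n-Bu4N)4[W10O32] (TBADT, 2 mol%), MeCN, 390 nm LEDs, rt, Ar
Reagents that add atoms: none
Why: Proposed new method: photoexcited decatungstate abstracts the hydridic formyl hydrogen of 5 (polarity-matched HAT), the nucleophilic acyl radical adds to the β-carbon of butenolide 9 on the face anti to the γ-CH2CO2Me group (setting C-7 trans to C-8), and the resulting electrophilic α-lactone radical takes the hydrogen back from the reduced polyoxometalate; the closest known reactions are TBADT hydroacylation of acyclic electron-poor alkenes with aliphatic aldehydes and anti-selective photochemical radical additions to 5-substituted 2(5H)-furanones, a combination not yet shown on a γ-stereogenic butenolide.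

Step 7
Reactants: 10 methyl 2-[(2R,3S)-3-{(3S)-6-[(tert-butyldiphenylsilyl)oxy]-3-methylhexanoyl}-5-oxooxolan-2-yl]acetate
Product: 12 (3aS,7aR)-5-{(2S)-5-[(tert-butyldiphenylsilyl)oxy]pentan-2-yl}-2,4-dioxo-2,3,3a,4,7,7a-hexahydro-1-benzofuran-6-yl trifluoromethanesulfonate, via enolised trione 11 (not isolated)
Conditions: LiHMDS (1.1 equiv), THF, −78 → −20 °C; then PhNTf2, −20 °C → rt
Reagents that add atoms: N-phenylbis(trifluoromethanesulfonimide), O=S(=O)(N(c1ccccc1)S(=O)(=O)C(F)(F)F)C(F)(F)F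
Why: The kinetic ketone enolate at the unhindered C-5 methylene undergoes a 6-exo intramolecular Claisen (Dieckmann-type) acylation on the methyl ester, and the resulting 1,3-dione enolate is O-sulfonylated at the less hindered oxygen remote from the ring fusion; no stereocentre is formed and the trans ring fusion is the one set in step 6.

Step 8
Reactants: 12 (3aS,7aR)-5-{(2S)-5-[(tert-butyldiphenylsilyl)oxy]pentan-2-yl}-2,4-dioxo-2,3,3a,4,7,7a-hexahydro-1-benzofuran-6-yl trifluoromethanesulfonate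
Product: 13 (3aS,7aR)-5-{(2S)-5-[(tert-butyldiphenylsilyl)oxy]pentan-2-yl}-6-(hydroxymethyl)-3,3a,7,7a-tetrahydro-1-benzofuran-2,4-dione
Conditions: Bu3SnCH2OH, Pd(PPh3)4 (5 mol%), LiCl, 1,4-dioxane, 90 °C
Reagents that add atoms: (tributylstannyl)methanol, CCCC[Sn](CCCC)(CCCC)CO
Why: Stille coupling (Kosugi hydroxymethylation) of the electron-poor β-triflyloxy enone installs C-14 with its oxygen under neutral conditions that do not enolise C-7.

Step 9
Reactants: 13 (3aS,7aR)-5-{(2S)-5-[(tert-butyldiphenylsilyl)oxy]pentan-2-yl}-6-(hydroxymethyl)-3,3a,7,7a-tetrahydro-1-benzofuran-2,4-dione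
Product: 14 (3aR,4S,7aR)-5-{(2S)-5-[(tert-butyldiphenylsilyl)oxy]pentan-2-yl}-4-hydroxy-6-(hydroxymethyl)-3a,4,7,7a-tetrahydro-1-benzofuran-2(3H)-one
Conditions: L-Selectride (2.2 equiv), THF, −78 °C; AcOH quench at −78 °C
Reagents that add atoms: none
Why: The bulky trialkylborohydride attacks the ketone from the equatorial direction and gives the pseudoaxial alcohol cis to the adjacent C-7–C-11 bond (as in cis-2-alkylcyclohexanols from 2-alkylcyclohexanones), 1,4-reduction being blocked by the fully substituted β-carbon; the cold acidic quench avoids lactone migration.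

Step 10
Reactants: 14 (3aR,4S,7aR)-5-{(2S)-5-[(tert-butyldiphenylsilyl)oxy]pentan-2-yl}-4-hydroxy-6-(hydroxymethyl)-3a,4,7,7a-tetrahydro-1-benzofuran-2(3H)-one
Product: 16 (3aR,4S,7aR)-5-{(2S)-5-[(tert-butyldiphenylsilyl)oxy]pentan-2-yl}-4-hydroxy-6-(hydroxymethyl)-3-methylidene-3a,4,7,7a-tetrahydro-1-benzofuran-2(3H)-one, via Mannich base 15 (not isolated)
Conditions: LDA (3.5 equiv), THF, −78 °C; CH2=NMe2+ I−, −78 → 0 °C; then MeI, MeOH, rt; aq. NaHCO3, CH2Cl2
Reagents that add atoms: N,N-dimethylmethyleneiminium iodide (Eschenmoser's salt), C=[N+](C)C.[I-]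
Why: Excess amide base forms the dialkoxide and the lactone enolate (an enolised lactone cannot be attacked by the C-6 alkoxide), Mannich aminomethylation and quaternisation/Hofmann-type elimination give the α-methylene lactone (Eschenmoser methylenation) without touching C-7.

Step 11
Reactants: 16 (3aR,4S,7aR)-5-{(2S)-5-[(tert-butyldiphenylsilyl)oxy]pentan-2-yl}-4-hydroxy-6-(hydroxymethyl)-3-methylidene-3a,4,7,7a-tetrahydro-1-benzofuran-2(3H)-one
Product: 17 [(3aR,4S,7aR)-5-{(2S)-5-[(tert-butyldiphenylsilyl)oxy]pentan-2-yl}-4-hydroxy-3-methylidene-2-oxo-2,3,3a,4,7,7a-hexahydro-1-benzofuran-6-yl]methyl 2-methylprop-2-enoate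
Conditions: methacrylic anhydride (1.05 equiv), Et3N, DMAP (5 mol%), CH2Cl2, −40 °C
Reagents that add atoms: methacrylic anhydride, CC(=C)C(=O)OC(=O)C(C)=C
Why: DMAP-catalysed acylation is selective for the primary allylic alcohol over the pseudoaxial secondary alcohol, which is flanked by the sec-alkyl-bearing alkene carbon and the ring fusion.

Step 12
Reactants: 17 [(3aR,4S,7aR)-5-{(2S)-5-[(tert-butyldiphenylsilyl)oxy]pentan-2-yl}-4-hydroxy-3-methylidene-2-oxo-2,3,3a,4,7,7a-hexahydro-1-benzofuran-6-yl]methyl 2-methylprop-2-enoate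
Product: 19 [(3aS,4S,7aR)-4-(acetyloxy)-5-[(2S)-5-(acetyloxy)pentan-2-yl]-3-methylidene-2-oxo-2,3,3a,4,7,7a-hexahydro-1-benzofuran-6-yl]methyl 2-methylprop-2-enoate, via desilylated diol 18 (not isolated)
Conditions: HF·pyridine, THF, 0 °C → rt; then Ac2O, pyridine, DMAP, rt
Reagents that add atoms: acetic anhydride, CC(=O)OC(C)=O
Why: Fluoride cleaves the silyl ether without harming the two acrylate-type esters, and DMAP-catalysed acetylation esterifies both free hydroxyls with retention at C-6 to give the target.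

## Compound list

1 | (S)-citronellal, (3S)-3,7-dimethyloct-6-enal | O=CC[C@@H](C)CCC=C(C)C | starting material
2 | (6S)-8,8-dimethoxy-2,6-dimethyloct-2-ene | COC(OC)C[C@@H](C)CCC=C(C)C | intermediate
3 | (4S)-6,6-dimethoxy-4-methylhexan-1-ol | COC(OC)C[C@@H](C)CCCO | intermediate
4 | tert-butyl{[(4S)-6,6-dimethoxy-4-methylhexyl]oxy}diphenylsilane | COC(OC)C[C@@H](C)CCCO[Si](c1ccccc1)(c1ccccc1)C(C)(C)C | intermediate
5 | (3S)-6-[(tert-butyldiphenylsilyl)oxy]-3-methylhexanal | O=CC[C@@H](C)CCCO[Si](c1ccccc1)(c1ccccc1)C(C)(C)C | intermediate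
6 | dimethyl (R)-malate, dimethyl (2R)-2-hydroxybutanedioate | COC(=O)C[C@@H](O)C(=O)OC | starting material
7 | methyl (3R)-3,4-dihydroxybutanoate | COC(=O)C[C@@H](O)CO | intermediate
8 | methyl (3R)-3-hydroxy-4-oxobutanoate | COC(=O)C[C@@H](O)C=O | intermediate
9 | methyl 2-[(2R)-5-oxo-2,5-dihydrofuran-2-yl]acetate | COC(=O)C[C@H]1OC(=O)C=C1 | intermediate
10 | methyl 2-[(2R,3S)-3-{(3S)-6-[(tert-butyldiphenylsilyl)oxy]-3-methylhexanoyl}-5-oxooxolan-2-yl]acetate (2,3-trans) | COC(=O)C[C@H]1OC(=O)C[C@@H]1C(=O)C[C@@H](C)CCCO[Si](c2ccccc2)(c2ccccc2)C(C)(C)C | intermediate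
11 | (3aS,7aR)-5-{(2S)-5-[(tert-butyldiphenylsilyl)oxy]pentan-2-yl}-6-hydroxy-3,3a,7,7a-tetrahydro-1-benzofuran-2,4-dione (enol form of the 2,4,6-trione, trans-fused) | OC1=C([C@@H](C)CCCO[Si](c3ccccc3)(c3ccccc3)C(C)(C)C)C(=O)[C@H]2CC(=O)O[C@@H]2C1 | intermediate
12 | (3aS,7aR)-5-{(2S)-5-[(tert-butyldiphenylsilyl)oxy]pentan-2-yl}-2,4-dioxo-2,3,3a,4,7,7a-hexahydro-1-benzofuran-6-yl trifluoromethanesulfonate | O=S(=O)(OC1=C([C@@H](C)CCCO[Si](c3ccccc3)(c3ccccc3)C(C)(C)C)C(=O)[C@H]2CC(=O)O[C@@H]2C1)C(F)(F)F | intermediate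
13 | (3aS,7aR)-5-{(2S)-5-[(tert-butyldiphenylsilyl)oxy]pentan-2-yl}-6-(hydroxymethyl)-3,3a,7,7a-tetrahydro-1-benzofuran-2,4-dione | OCC1=C([C@@H](C)CCCO[Si](c3ccccc3)(c3ccccc3)C(C)(C)C)C(=O)[C@H]2CC(=O)O[C@@H]2C1 | intermediate
14 | (3aR,4S,7aR)-5-{(2S)-5-[(tert-butyldiphenylsilyl)oxy]pentan-2-yl}-4-hydroxy-6-(hydroxymethyl)-3a,4,7,7a-tetrahydro-1-benzofuran-2(3H)-one (4-OH cis to C-3a–C-3) | OCC1=C([C@@H](C)CCCO[Si](c3ccccc3)(c3ccccc3)C(C)(C)C)[C@@H](O)[C@H]2CC(=O)O[C@@H]2C1 | intermediate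
15 | (3aR,4S,7aR)-5-{(2S)-5-[(tert-butyldiphenylsilyl)oxy]pentan-2-yl}-3-[(dimethylamino)methyl]-4-hydroxy-6-(hydroxymethyl)-3a,4,7,7a-tetrahydro-1-benzofuran-2(3H)-one (C-3 epimers) | OCC1=C([C@@H](C)CCCO[Si](c3ccccc3)(c3ccccc3)C(C)(C)C)[C@@H](O)[C@H]2C(CN(C)C)C(=O)O[C@@H]2C1 | intermediate
16 | (3aR,4S,7aR)-5-{(2S)-5-[(tert-butyldiphenylsilyl)oxy]pentan-2-yl}-4-hydroxy-6-(hydroxymethyl)-3-methylidene-3a,4,7,7a-tetrahydro-1-benzofuran-2(3H)-one | OCC1=C([C@@H](C)CCCO[Si](c3ccccc3)(c3ccccc3)C(C)(C)C)[C@@H](O)[C@H]2C(=C)C(=O)O[C@@H]2C1 | intermediate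
17 | [(3aR,4S,7aR)-5-{(2S)-5-[(tert-butyldiphenylsilyl)oxy]pentan-2-yl}-4-hydroxy-3-methylidene-2-oxo-2,3,3a,4,7,7a-hexahydro-1-benzofuran-6-yl]methyl 2-methylprop-2-enoate | C=C(C)C(=O)OCC1=C([C@@H](C)CCCO[Si](c3ccccc3)(c3ccccc3)C(C)(C)C)[C@@H](O)[C@H]2C(=C)C(=O)O[C@@H]2C1 | intermediate
18 | [(3aR,4S,7aR)-4-hydroxy-5-[(2S)-5-hydroxypentan-2-yl]-3-methylidene-2-oxo-2,3,3a,4,7,7a-hexahydro-1-benzofuran-6-yl]methyl 2-methylprop-2-enoate | C=C(C)C(=O)OCC1=C([C@@H](C)CCCO)[C@@H](O)[C@H]2C(=C)C(=O)O[C@@H]2C1 | intermediate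
19 | [(3aS,4S,7aR)-4-(acetyloxy)-5-[(2S)-5-(acetyloxy)pentan-2-yl]-3-methylidene-2-oxo-2,3,3a,4,7,7a-hexahydro-1-benzofuran-6-yl]methyl 2-methylprop-2-enoate (CNP0157277.1) | C=C(C)C(=O)OCC1=C([C@@H](C)CCCOC(C)=O)[C@@H](OC(C)=O)[C@H]2C(=C)C(=O)O[C@@H]2C1 | target

## Step count and risks

Total steps: 12. Longest linear sequence: 10 (steps 1–3 and 6–12 from (S)-citronellal; the malate branch is steps 4–5).

The three steps most likely to fail:

Step 6 (the proposed photochemical hydroacylation). Risks are competing hydrogen abstraction at the tertiary C–H or the silyloxy-CH2 of 5 and slow addition to the β-substituted lactone. The fallback is known polar umpolung chemistry and sets out from 5 and 9. Aldehyde 5 is converted with propane-1,3-dithiol and BF3·OEt2 into 2-{(2S)-5-[(tert-butyldiphenylsilyl)oxy]-2-methylpentyl}-1,3-dithiane F1. F1 is lithiated with n-BuLi and added 1,4 to butenolide 9 in THF/DMPU at −78 °C, anti to the γ-substituent as for other 5-substituted butenolides, to give the dithioketal lactone methyl 2-[(2R,3S)-3-(2-{(2S)-5-[(tert-butyldiphenylsilyl)oxy]-2-methylpentyl}-1,3-dithian-2-yl)-5-oxooxolan-2-yl]acetate F2. Oxidative unmasking with I2/NaHCO3 in aqueous acetone returns to the route at 10.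

Step 7 (Claisen ring closure and regioselective triflation). Risks are β-elimination or C-7 epimerisation under base and sulfonylation at the wrong dione oxygen. The fallback sets out from 11, which is isolated by acidifying after the Claisen stage. Condensation with thiophenol (cat. TsOH, benzene, reflux with water removal) is reversible, so the sulfur settles under thermodynamic control on the less hindered carbonyl carbon, giving the vinylogous thioester (3aS,7aR)-5-{(2S)-5-[(tert-butyldiphenylsilyl)oxy]pentan-2-yl}-6-(phenylsulfanyl)-3,3a,7,7a-tetrahydro-1-benzofuran-2,4-dione F3. Liebeskind–Srogl coupling of F3 with Bu3SnCH2OH (Pd2dba3, tri-2-furylphosphine, copper(I) thiophene-2-carboxylate, THF, 50 °C) returns to the route at 13.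

Step 9 (facial selectivity of the ketone reduction, with possible lactone migration to the cis C-6 alkoxide). The fallback sets out from 13. Luche reduction (NaBH4, CeCl3·7H2O, MeOH, −78 °C) delivers hydride axially and gives the C-4 epimeric diol (3aR,4R,7aR)-5-{(2S)-5-[(tert-butyldiphenylsilyl)oxy]pentan-2-yl}-4-hydroxy-6-(hydroxymethyl)-3a,4,7,7a-tetrahydro-1-benzofuran-2(3H)-one F4, whose trans alkoxide cannot form the cis-fused isomeric lactone. Double Mitsunobu esterification with chloroacetic acid (PPh3, DIAD, THF) inverts the secondary carbinol and esterifies the primary one, giving [(3aS,4S,7aR)-5-{(2S)-5-[(tert-butyldiphenylsilyl)oxy]pentan-2-yl}-4-[(chloroacetyl)oxy]-2-oxo-2,3,3a,4,7,7a-hexahydro-1-benzofuran-6-yl]methyl chloroacetate F5. Neutral removal of both chloroacetates with thiourea/NaHCO3 in ethanol returns to the route at 14.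

Further compounds

F1 | step 6 | 2-{(2S)-5-[(tert-butyldiphenylsilyl)oxy]-2-methylpentyl}-1,3-dithiane | C1(C[C@@H](C)CCCO[Si](c2ccccc2)(c2ccccc2)C(C)(C)C)SCCCS1
F2 | step 6 | methyl 2-[(2R,3S)-3-(2-{(2S)-5-[(tert-butyldiphenylsilyl)oxy]-2-methylpentyl}-1,3-dithian-2-yl)-5-oxooxolan-2-yl]acetate | COC(=O)C[C@H]1OC(=O)C[C@@H]1C3(C[C@@H](C)CCCO[Si](c2ccccc2)(c2ccccc2)C(C)(C)C)SCCCS3
F3 | step 7 | (3aS,7aR)-5-{(2S)-5-[(tert-butyldiphenylsilyl)oxy]pentan-2-yl}-6-(phenylsulfanyl)-3,3a,7,7a-tetrahydro-1-benzofuran-2,4-dione | c4ccccc4SC1=C([C@@H](C)CCCO[Si](c3ccccc3)(c3ccccc3)C(C)(C)C)C(=O)[C@H]2CC(=O)O[C@@H]2C1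
F4 | step 9 | (3aR,4R,7aR)-5-{(2S)-5-[(tert-butyldiphenylsilyl)oxy]pentan-2-yl}-4-hydroxy-6-(hydroxymethyl)-3a,4,7,7a-tetrahydro-1-benzofuran-2(3H)-one | OCC1=C([C@@H](C)CCCO[Si](c3ccccc3)(c3ccccc3)C(C)(C)C)[C@H](O)[C@H]2CC(=O)O[C@@H]2C1
F5 | step 9 | [(3aS,4S,7aR)-5-{(2S)-5-[(tert-butyldiphenylsilyl)oxy]pentan-2-yl}-4-[(chloroacetyl)oxy]-2-oxo-2,3,3a,4,7,7a-hexahydro-1-benzofuran-6-yl]methyl chloroacetate | ClCC(=O)OCC1=C([C@@H](C)CCCO[Si](c3ccccc3)(c3ccccc3)C(C)(C)C)[C@@H](OC(=O)CCl)[C@H]2CC(=O)O[C@@H]2C1
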